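## Compound numbering

1 diisopropyl squarate; 2 hydroxycyclobutenone from its mono-reduction (not isolated); 3 semisquarate; 4 5-ethynyl-1,2,3-trimethoxybenzene; 5 its lithium acetylide (not isolated); 6 lithium hemiaminal alkoxide (not isolated); 7 arylpropynal; 8 (E)-1,2-bis(tributylstannyl)ethene; 9 (E)-2-(tributylstannyl)ethenyllithium (not isolated); 10 stannyl enynol; 11 its TBS ether; 12 alkenyllithium (not isolated); 13 lithium alkoxide (not isolated); 14 cyclobutenone, substrate of the key step; 15 dienylketene (not isolated); 16 cyclohexadienone (not isolated); 17 phenol, product of the key step; 18 phenol carbinol; 19 2-hydroxyaryl ynone; 20 enaminone (not isolated); 21 7-O-isopropyl flavone; 22 aryloxydichloroborane (not isolated); 23 Prosogerin D.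

## Analysis of the target

Prosogerin D (23) is a flavone: a benzo ring A (C4a, C5, C6, C7, C8, C8a) fused to a 4-pyranone ring C (O1, C2, C3, C4, C4a, C8a), with a 3,4,5-trimethoxyphenyl ring B on C2. The molecule has no stereocentre and no configurable double bond, so nothing has to be controlled in space and the task is regiochemical. Ring A carries three oxygens in a 1,2,4 relationship: O1 on C8a, a free hydroxyl on C7 and a methoxy group on C6, while C5 and C8 carry hydrogen. The sensitive points are the 7-hydroxyl (para to the C4 carbonyl through C4a, hence an acidic vinylogous acid), the pyranone (an electrophile at C2) and the flanked 4′-methoxy group of ring B (the methyl ether most exposed to Lewis acids). The difficulty is twofold: O6 and O7 are neighbours that differ only by one methyl group, so routes from a preformed trioxygenated benzene depend on selective protection, and closure of ring C from a 2-hydroxyaryl ynone can give the five-membered aurone instead of the chromone. The plan rests on the run C8a(O)–C8(H)–C7(O)–C6(O) of ring A: its pattern O, H, O, O is that of the four ring carbons of a 4-oxygenated 3-alkoxycyclobutenone, so these atoms can come from a squarate ester with each oxygen attached and labelled before ring A exists. The two remaining ring-A atoms, C5 and C4a, are then the two carbons of an alkenyl group that already carries C4, C3, C2 and ring B.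

## Retrosynthetic reasoning

**O7–isopropyl.** Prosogerin D (23) is traced back to its 7-O-isopropyl ether 21 by cutting the O7–alkyl bond. The isopropyl group is the alkoxy group that the four-carbon building block 3 brings with it, so no protecting-group step is spent on O7. A secondary alkyl aryl ether can be cleaved by a boron trihalide without loss of methyl ethers. Keeping the acidic 7-hydroxyl masked until the end lets it pass through organolithium, oxidation and amine steps.

**O1–C2.** Ring C of 21 is opened at the O1–C2 bond to give the 2-hydroxyaryl ynone 19. This cut keeps the whole C4–C3–C2–ring B chain in one piece and leaves a single heteroatom–carbon bond to be made. The forward reaction must close six-membered, through oxygen attack on C2, rather than five-membered on C3. Routing the closure through the amine adduct 20 makes C2 the only electrophilic carbon.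

**Oxidation level at C4.** The C4 carbonyl of 19 is taken back to the carbinol 18 and further to its silyl ether 17. An ynone cannot survive the alkenyllithium chemistry needed earlier, whereas a silyl-protected carbinol can. A benzylic, propargylic alcohol is the easiest kind to re-oxidise under neutral conditions.

**C8a–C4a, the key disconnection.** Ring A of 17 is cut between C8a and C4a and unfolded through dienone 16 and dienylketene 15 to the four-membered ring of 14. Each of the four contiguous carbons C8a, C8, C7 and C6 already bears its final substituent in 14 (carbonyl oxygen, hydrogen, isopropoxy, methoxy). Ring strain and aromatisation drive the forward reaction, which needs only heat. This moves the regiochemical problem of ring A out of aromatic chemistry and into carbonyl addition chemistry.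

**C6–C5 and O6–methyl.** Cyclobutenone 14 is cut at the bond between its quaternary carbon (future C6) and the alkenyl carbon (future C5), and at the O–methyl bond, giving alkoxide 13 and then alkenyllithium 12 plus semisquarate 3. The two carbonyl groups of 3 differ: one is the terminus of a vinylogous ester, the other is ketone-like. Addition to the ketone-like one puts the new quaternary carbon next to the isopropoxy carbon, as the C6/C7 relationship requires. Methylation of the resulting alkoxide installs the O6 methyl group, so O6 and O7 are distinguished by construction.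

**Semisquarate.** Compound 3 comes from diisopropyl squarate 1 by removing one alkoxy-bearing carbon's oxygen function, through mono-reduction to 2 and acid-induced loss of the alcohol. This turns one of the two equivalent enol-ether carbons into the C–H that becomes C8.

**C4–C4a.** Alkenyllithium 12 comes from stannane 11, and 11 from alcohol 10. Alcohol 10 is cut between the carbinol carbon (future C4) and the alkene carbon (future C4a) into ynal 7 and the two-carbon nucleophile 9, obtained from distannane 8. Cutting there uses a symmetric, geometrically pure two-carbon unit, so the (E) alkene and the tin handle for the later lithiation arrive together and no hydrostannation of a diyne is needed.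

**C4–C3.** Ynal 7 is cut between the formyl carbon and the alkyne into the acetylide 5 of arylalkyne 4 and a formamide, through adduct 6. Ring B, with its three methyl ethers, is bought ready-made.

## Alternatives that were turned down

**Alternative 1:** Ring C is cut at three bonds at once, C4a–C4, C4–C3 and O1–C2, into iodophenol A2, the arylalkyne 4 of the present route and a one-carbon carbonyl unit. In the forward step, PdCl2(PPh3)2 (a divalent palladium precatalyst reduced in the flask to zerovalent palladium) in a secondary amine under carbonylative conditions inserts into the C–I bond, takes up the carbonyl carbon and couples the acyl group with the alkyne. The amine then steers closure to the chromone A1, and hydrogenolysis of the benzyl ether gives 23.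
- For it: three bonds and a ring in one operation, full convergence, no isolated ynone, and very few steps once A2 is in hand. On step economy and convergence it is stronger than the chosen route.
- Against it: the whole ring-A problem is moved into A2, a 1,2,4,5-tetrasubstituted benzene whose O6 methyl, O7 benzyl, free O1–H and iodine must be placed by selective alkylation of neighbouring oxygens and by directing effects in an electrophilic iodination. The electron-rich ortho-iodophenol is also slow in oxidative addition, so non-carbonylative coupling and benzofuran formation compete.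
- Comparison: the chosen strategy is longer. In exchange, each oxygen is bonded to its carbon before ring A exists, ring A is assembled without relying on directing effects, and the ring-forming step needs no metal and no pressurised gas.

**Alternative 2:** Ring A is cut at C6–C5 and C8a–C4a into the 1,3-bis(silyloxy)diene A4 (C6, C7, C8, C8a with their oxygens) and the terminal triple bond of the cross-conjugated diynone A5 (C5, C4a, with C4, C3, C2 and ring B attached). In the forward step, the nucleophilic methoxy-bearing diene terminus bonds to the terminal alkyne carbon and the ketene-acetal carbon to the internal one. Loss of one methoxy group as the alcohol aromatises the ring, and desilylation on work-up gives A3, the 7-hydroxy analogue of 19, one amine-promoted closure away from 23.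
- For it: it is the shortest of all the plans, needs no protecting group on O7, and differentiates O6 from O7 through the diene. On step count it is stronger than the chosen route.
- Against it: A5 has two triple bonds activated by the same carbonyl, and only sterics favour the terminal one. A terminal ynone is prone to polymerisation and to open-chain Mukaiyama–Michael addition without ring closure. A4 is a moisture-sensitive mixture of geometric isomers. In A3 the free 7-hydroxyl, once ionised, is conjugated to the ynone carbonyl and lowers the electrophilicity needed for ring C closure.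
- Comparison: the chosen strategy spends more steps but closes ring A intramolecularly in a pericyclic step whose regiochemistry cannot vary, and it carries O7 masked through the closure of ring C.

**Alternative 3:** Ring A is cut at C6–C5, C4a–C8a and C8a–C8 into the alkenyl(methoxy)carbene complex A7 of zerovalent chromium (C6, C7, C8), one carbonyl ligand (C8a with O1) and the terminal alkyne of diyne A8 (C5, C4a). On heating, a Dötz benzannulation gives A6 after oxidative demetalation: alkyne insertion, carbonyl insertion to a metal-bound dienylketene, electrocyclisation and tautomerisation.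
- For it: three components are joined convergently, the regiochemistry that places the substituted alkyne carbon next to the new phenol is well established, and A6 differs from 17 only in carrying tert-butyl in place of isopropyl. The final ether cleavage would therefore need only a protic acid, which is milder than the boron Lewis acid of the chosen route.
- Against it: chromium is used stoichiometrically. The electron-rich alkoxyalkenyl carbene complex has to be made from a lithiated enol ether, Cr(CO)6 and a hard methylating agent, and such complexes are prone to products without carbonyl insertion. The second alkyne of A8 can also insert.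
- Comparison: both routes pass through a dienylketene and a 6π closure and have the same endgame. The chosen route generates the ketene without a metal, from a precursor made by two ordinary carbonyl additions, so fewer selectivities are in play.

Key step: step 6

Remark: the stereocentres that appear on the way (the carbinol carbon that becomes C4 and the quaternary cyclobutenone carbon) are carried as racemates or diastereomer mixtures, because all are erased before the target; compound 8 is taken as a purchasable reagent.

## Route

Step 1
Reactants: 1 diisopropyl squarate (3,4-diisopropoxycyclobut-3-ene-1,2-dione)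
Product: 3 3-isopropoxycyclobut-3-ene-1,2-dione, via hydroxycyclobutenone 2 (not isolated)
Conditions: LiAlH(OtBu)3, THF, −78 to 0 °C; then 6 M HCl, CH2Cl2, rt
Reagents that add atoms: water (from the aqueous HCl), O
Why: Bulky-hydride reduction of a squarate ester should stop after one carbonyl, because the adduct is an alkoxide whose remaining carbonyl is a deactivated vinylogous ester. Acid then ionises the allylic hydroxyl of 2, water returns at the distal alkoxy-bearing carbon and isopropanol is expelled (reduction followed by vinylogous acetal hydrolysis), leaving the semisquarate.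

Step 2
Reactants: 4 5-ethynyl-1,2,3-trimethoxybenzene
Product: 7 3-(3,4,5-trimethoxyphenyl)prop-2-ynal, via lithium arylacetylide 5 (not isolated), via lithium hemiaminal alkoxide 6 (not isolated)
Conditions: n-BuLi, THF, −40 °C; DMF, −40 °C to rt; reverse quench into 10% aq KH2PO4/MTBE, 5 °C
Reagents that add atoms: N,N-dimethylformamide (DMF), CN(C)C=O
Why: Formylation of a lithium acetylide with a formamide. The tetrahedral adduct 6 should not collapse until the buffered reverse quench, so the liberated dimethylamine is protonated before it can add to the ynal.

Step 3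
Reactants: 8 (E)-1,2-bis(tributylstannyl)ethene; 7 3-(3,4,5-trimethoxyphenyl)prop-2-ynal
Product: 10 racemic (E)-1-(tributylstannyl)-5-(3,4,5-trimethoxyphenyl)pent-1-en-4-yn-3-ol, via stannylvinyllithium 9 (not isolated)
Conditions: 8 (1.1 equiv), n-BuLi (1.0 equiv), THF, −78 °C; then 7, −78 °C; sat. aq NH4Cl
Reagents that add atoms: none
Why: Tin–lithium exchange on a vinylstannane proceeds with retention of the (E) geometry and, with one equivalent of alkyllithium at −78 °C, should stop at the mono-lithio species 9, which adds 1,2 to the ynal carbonyl. The new carbinol centre forms racemic, which is acceptable because it becomes the C4 carbonyl.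

Step 4
Reactants: 10 racemic (E)-1-(tributylstannyl)-5-(3,4,5-trimethoxyphenyl)pent-1-en-4-yn-3-ol
Product: 11 racemic tert-butyldimethyl{[(E)-1-(tributylstannyl)-5-(3,4,5-trimethoxyphenyl)pent-1-en-4-yn-3-yl]oxy}silane
Conditions: TBSCl, imidazole, DMF, 0 °C to rt
Reagents that add atoms: tert-butyldimethylsilyl chloride (TBSCl), CC(C)(C)[Si](C)(C)Cl
Why: Imidazole-promoted silylation of a secondary alcohol. The basic medium leaves the acid-sensitive vinylstannane intact, and the silyl ether masks the hydroxyl for the organolithium step.

Step 5
Reactants: 11 racemic tert-butyldimethyl{[(E)-1-(tributylstannyl)-5-(3,4,5-trimethoxyphenyl)pent-1-en-4-yn-3-yl]oxy}silane; 3 3-isopropoxycyclobut-3-ene-1,2-dione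
Product: 14 3-isopropoxy-4-methoxy-4-[(E)-3-(tert-butyldimethylsilyloxy)-5-(3,4,5-trimethoxyphenyl)pent-1-en-4-ynyl]cyclobut-2-en-1-one (diastereomer mixture), via alkenyllithium 12 (not isolated), via lithium alkoxide 13 (not isolated)
Conditions: n-BuLi, THF, −78 °C; cannulation into 3, THF, −78 °C; then MeOTf, −78 to 0 °C
Reagents that add atoms: methyl trifluoromethanesulfonate (MeOTf), COS(=O)(=O)C(F)(F)F
Why: A second tin–lithium exchange gives alkenyllithium 12 with retention of geometry. Organolithium reagents add to a 3-alkoxycyclobutenedione at the ketone-like carbonyl next to the alkoxy-bearing carbon, not at the vinylogous ester carbonyl, which places the new quaternary carbon (future C6) beside the isopropoxy carbon (future C7). Trapping alkoxide 13 with a hard methylating agent at low temperature fixes the O6 methyl group; the quaternary centre forms without control, which is immaterial because it becomes an aromatic carbon.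

Step 6
Reactants: 14 3-isopropoxy-4-methoxy-4-[(E)-3-(tert-butyldimethylsilyloxy)-5-(3,4,5-trimethoxyphenyl)pent-1-en-4-ynyl]cyclobut-2-en-1-one (diastereomer mixture)
Product: 17 racemic 5-isopropoxy-4-methoxy-2-[1-(tert-butyldimethylsilyloxy)-3-(3,4,5-trimethoxyphenyl)prop-2-ynyl]phenol, via dienylketene 15 (not isolated), via cyclohexadienone 16 (not isolated)
Conditions: PhMe (degassed, 0.02 M), 110 °C, Ar
Reagents that add atoms: none
Why: Heating should break the bond between the carbonyl carbon and the quaternary carbon of the cyclobutenone in a conrotatory 4π electrocyclic opening to vinylketene 15, driven by ring strain and by the aromatic ring that follows. The selectivity the step needs is inward rotation of the alkenyl group, and the methoxy group on the same carbon secures it: a lone-pair donor on the breaking bond turns outward, which leaves the alkenyl group Z to the ketene across the new C7=C6 double bond. The (3Z)-dienylketene 15 then closes ring A by a thermally allowed disrotatory 6π electrocyclisation in which the ketene carbon (future C8a) bonds to the distal alkene carbon (future C4a), forming a six-membered carbocycle from an all-carbon triene. Dienone 16 carries a transient sp3 centre at C4a that is erased when its hydrogen moves to oxygen to give phenol 17, so no lasting stereocentre is created and the carbinol centre stays racemic. The closest known reaction type is the Moore rearrangement, the thermal ring expansion of 4-alkenyl-4-alkoxycyclobutenones to mono-protected hydroquinones. Regiochemistry cannot vary in this step, since C8a keeps the ketene oxygen, C8 the hydrogen, C7 the isopropoxy and C6 the methoxy group exactly as they stood on the four-membered ring. Chemoselectivity requires only that the ketene is not intercepted, which the intramolecular closure in dilute, dry, non-nucleophilic solvent should ensure; the aryl alkyne is not conjugated to the ketene, and the (E)-alkene keeps the bulky carbinol substituent outside the closing termini.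

Step 7
Reactants: 17 racemic 5-isopropoxy-4-methoxy-2-[1-(tert-butyldimethylsilyloxy)-3-(3,4,5-trimethoxyphenyl)prop-2-ynyl]phenol
Product: 18 racemic 2-[1-hydroxy-3-(3,4,5-trimethoxyphenyl)prop-2-ynyl]-5-isopropoxy-4-methoxyphenol
Conditions: TBAF, AcOH, THF, 0 °C to rt
Reagents that add atoms: none
Why: Fluoride-mediated cleavage of a secondary silyl ether. Buffering with AcOH keeps the phenol largely un-ionised and avoids base-induced reactions of the ortho-hydroxybenzylic, propargylic alcohol.

Step 8
Reactants: 18 racemic 2-[1-hydroxy-3-(3,4,5-trimethoxyphenyl)prop-2-ynyl]-5-isopropoxy-4-methoxyphenol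
Product: 19 1-(2-hydroxy-4-isopropoxy-5-methoxyphenyl)-3-(3,4,5-trimethoxyphenyl)prop-2-yn-1-one
Conditions: activated MnO2, CH2Cl2, rt
Reagents that add atoms: none
Why: The carbinol is both benzylic and propargylic, the class of alcohol that MnO2 oxidises chemoselectively under neutral heterogeneous conditions. Ortho-hydroxybenzylic alcohols are oxidised this way without protection of the phenol, and the product is stabilised by the hydrogen bond between O1–H and the new carbonyl.

Step 9
Reactants: 19 1-(2-hydroxy-4-isopropoxy-5-methoxyphenyl)-3-(3,4,5-trimethoxyphenyl)prop-2-yn-1-one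
Product: 21 7-isopropoxy-6-methoxy-2-(3,4,5-trimethoxyphenyl)-4H-chromen-4-one, via enaminone 20 (not isolated)
Conditions: Et2NH, EtOH, rt to reflux
Reagents that add atoms: none
Why: Conjugate addition of the secondary amine to the ynone gives enaminone 20, in which C3 is nucleophilic and C2 is the only electrophilic carbon. The phenol oxygen should therefore close ring C by a 6-endo-trig addition–elimination at C2 that expels the amine, and the 5-exo path to the aurone is shut off.

Step 10
Reactants: 21 7-isopropoxy-6-methoxy-2-(3,4,5-trimethoxyphenyl)-4H-chromen-4-one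
Product: 23 Prosogerin D (7-hydroxy-6-methoxy-2-(3,4,5-trimethoxyphenyl)-4H-chromen-4-one), via aryloxydichloroborane 22 (not isolated)
Conditions: BCl3 (excess), CH2Cl2, −78 to 0 °C; then H2O
Reagents that add atoms: none
Why: Lewis-acid dealkylation of an aryl ether: BCl3 binds the ether oxygen and the secondary alkyl group leaves as 2-chloropropane through a cation-like transition state that a methyl group cannot match, so aryl methyl ethers, including one ortho to the isopropoxy group, should survive at low temperature. Excess reagent is needed because the pyranone carbonyl binds one equivalent; water hydrolyses 22 to the phenol.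

## Compound list

1 | diisopropyl squarate (3,4-diisopropoxycyclobut-3-ene-1,2-dione) | CC(C)OC1=C(OC(C)C)C(=O)C1=O | starting material
2 | racemic 4-hydroxy-2,3-diisopropoxycyclobut-2-en-1-one | CC(C)OC1=C(OC(C)C)C(O)C1=O | intermediate
3 | 3-isopropoxycyclobut-3-ene-1,2-dione | CC(C)OC1=CC(=O)C1=O | intermediate
4 | 5-ethynyl-1,2,3-trimethoxybenzene | C#Cc1cc(OC)c(OC)c(OC)c1 | starting material
5 | lithium (3,4,5-trimethoxyphenyl)acetylide | [Li]C#Cc1cc(OC)c(OC)c(OC)c1 | intermediate
6 | racemic lithium 1-(dimethylamino)-3-(3,4,5-trimethoxyphenyl)prop-2-yn-1-olate | [Li]OC(N(C)C)C#Cc1cc(OC)c(OC)c(OC)c1 | intermediate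
7 | 3-(3,4,5-trimethoxyphenyl)prop-2-ynal | O=CC#Cc1cc(OC)c(OC)c(OC)c1 | intermediate
8 | (E)-1,2-bis(tributylstannyl)ethene | CCCC[Sn](CCCC)(CCCC)/C=C/[Sn](CCCC)(CCCC)CCCC | starting material
9 | (E)-2-(tributylstannyl)ethenyllithium | [Li]/C=C/[Sn](CCCC)(CCCC)CCCC | intermediate
10 | racemic (E)-1-(tributylstannyl)-5-(3,4,5-trimethoxyphenyl)pent-1-en-4-yn-3-ol | CCCC[Sn](CCCC)(CCCC)/C=C/C(O)C#Cc1cc(OC)c(OC)c(OC)c1 | intermediate
11 | racemic tert-butyldimethyl{[(E)-1-(tributylstannyl)-5-(3,4,5-trimethoxyphenyl)pent-1-en-4-yn-3-yl]oxy}silane | CCCC[Sn](CCCC)(CCCC)/C=C/C(O[Si](C)(C)C(C)(C)C)C#Cc1cc(OC)c(OC)c(OC)c1 | intermediate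
12 | racemic [(E)-3-(tert-butyldimethylsilyloxy)-5-(3,4,5-trimethoxyphenyl)pent-1-en-4-ynyl]lithium | [Li]/C=C/C(O[Si](C)(C)C(C)(C)C)C#Cc1cc(OC)c(OC)c(OC)c1 | intermediate
13 | lithium 2-isopropoxy-4-oxo-1-[(E)-3-(tert-butyldimethylsilyloxy)-5-(3,4,5-trimethoxyphenyl)pent-1-en-4-ynyl]cyclobut-2-en-1-olate (diastereomer mixture) | [Li]OC1(/C=C/C(O[Si](C)(C)C(C)(C)C)C#Cc2cc(OC)c(OC)c(OC)c2)C(OC(C)C)=CC1=O | intermediate
14 | 3-isopropoxy-4-methoxy-4-[(E)-3-(tert-butyldimethylsilyloxy)-5-(3,4,5-trimethoxyphenyl)pent-1-en-4-ynyl]cyclobut-2-en-1-one (diastereomer mixture) | O=C1C=C(OC(C)C)C1(OC)/C=C/C(O[Si](C)(C)C(C)(C)C)C#Cc1cc(OC)c(OC)c(OC)c1 | intermediate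
15 | racemic (3Z,5E)-7-(tert-butyldimethylsilyloxy)-3-isopropoxy-4-methoxy-9-(3,4,5-trimethoxyphenyl)nona-1,3,5-trien-8-yn-1-one | O=C=C/C(OC(C)C)=C(OC)\C=C\C(O[Si](C)(C)C(C)(C)C)C#Cc1cc(OC)c(OC)c(OC)c1 | intermediate
16 | 6-[1-(tert-butyldimethylsilyloxy)-3-(3,4,5-trimethoxyphenyl)prop-2-ynyl]-3-isopropoxy-4-methoxycyclohexa-2,4-dien-1-one (diastereomer mixture) | O=C1C=C(OC(C)C)C(OC)=CC1C(O[Si](C)(C)C(C)(C)C)C#Cc1cc(OC)c(OC)c(OC)c1 | intermediate
17 | racemic 5-isopropoxy-4-methoxy-2-[1-(tert-butyldimethylsilyloxy)-3-(3,4,5-trimethoxyphenyl)prop-2-ynyl]phenol | COc1cc(C(O[Si](C)(C)C(C)(C)C)C#Cc2cc(OC)c(OC)c(OC)c2)c(O)cc1OC(C)C | intermediate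
18 | racemic 2-[1-hydroxy-3-(3,4,5-trimethoxyphenyl)prop-2-ynyl]-5-isopropoxy-4-methoxyphenol | COc1cc(C(O)C#Cc2cc(OC)c(OC)c(OC)c2)c(O)cc1OC(C)C | intermediate
19 | 1-(2-hydroxy-4-isopropoxy-5-methoxyphenyl)-3-(3,4,5-trimethoxyphenyl)prop-2-yn-1-one | COc1cc(C(=O)C#Cc2cc(OC)c(OC)c(OC)c2)c(O)cc1OC(C)C | intermediate
20 | (E)-3-(diethylamino)-1-(2-hydroxy-4-isopropoxy-5-methoxyphenyl)-3-(3,4,5-trimethoxyphenyl)prop-2-en-1-one | COc1cc(C(=O)/C=C(/N(CC)CC)c2cc(OC)c(OC)c(OC)c2)c(O)cc1OC(C)C | intermediate
21 | 7-isopropoxy-6-methoxy-2-(3,4,5-trimethoxyphenyl)-4H-chromen-4-one | COc1cc2c(=O)cc(-c3cc(OC)c(OC)c(OC)c3)oc2cc1OC(C)C | intermediate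
22 | dichloro{[6-methoxy-4-oxo-2-(3,4,5-trimethoxyphenyl)-4H-chromen-7-yl]oxy}borane | COc1cc2c(=O)cc(-c3cc(OC)c(OC)c(OC)c3)oc2cc1OB(Cl)Cl | intermediate
23 | Prosogerin D, 7-hydroxy-6-methoxy-2-(3,4,5-trimethoxyphenyl)-4H-chromen-4-one | COc1cc2c(=O)cc(-c3cc(OC)c(OC)c(OC)c3)oc2cc1O | target

## Step count and least certain steps

Total step count: 10. Longest linear sequence: 9 steps (from 4 through steps 2 to 10); step 1 is a one-step branch that joins at step 5.

**Step 6 (key step).** The ring expansion itself is well precedented; the new variable is the side chain. The most likely failure is thermal loss of silanol from the ortho-hydroxybenzylic, propargylic silyl ether once phenol 17 has formed (quinone methide formation), or addition of the new phenol to the alkyne. This becomes more likely if ring opening of the 3-alkoxycyclobutenone needs the upper end of the temperature range (p-xylene, 138 °C). The fallback forms the C4–C3 bond after the ring expansion instead of before it, so that the thermolysis is run with an inert side chain; it sets out from semisquarate 3 and returns at 18.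
- Commercial 3,3-diethoxyprop-1-yne would be hydrostannylated (Bu3SnH, AIBN, 80 °C) to (E)-3,3-diethoxy-1-(tributylstannyl)prop-1-ene F1.
- Tin–lithium exchange (n-BuLi, THF, −78 °C), addition to 3 and trapping with MeOTf as in step 5 would give 4-[(E)-3,3-diethoxyprop-1-enyl]-3-isopropoxy-4-methoxycyclobut-2-en-1-one F2.
- The same thermal ring expansion would give 2-(diethoxymethyl)-5-isopropoxy-4-methoxyphenol F3, and dilute aqueous acid would free 2-hydroxy-4-isopropoxy-5-methoxybenzaldehyde F4.
- Two equivalents of lithium acetylide 5 (the first is consumed by the phenol) would add to F4 and give 18, from which steps 8 to 10 follow.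

**Step 5.** The most likely failure is proton transfer in place of, or after, tin–lithium exchange: the C–H on the silyloxy carbon of 11 is allylic and propargylic, so n-BuLi or alkenyllithium 12 may remove it. In addition, slow O-methylation of the hindered alkoxide 13 in THF could allow ring opening of the alkoxide on warming. The fallback changes the metalation precursor and separates the methylation; it sets out from 11 and returns at 14.
- Iododestannylation (I2, CH2Cl2, 0 °C) would give racemic tert-butyl{[(E)-1-iodo-5-(3,4,5-trimethoxyphenyl)pent-1-en-4-yn-3-yl]oxy}dimethylsilane F5.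
- Iodine–lithium exchange with t-BuLi (2 equiv) in Et2O at −100 °C, which is far faster than deprotonation, would give 12, added at once to 3.
- NH4Cl quench would give 4-hydroxy-3-isopropoxy-4-[(E)-3-(tert-butyldimethylsilyloxy)-5-(3,4,5-trimethoxyphenyl)pent-1-en-4-ynyl]cyclobut-2-en-1-one F6 as a diastereomer mixture, and methylation with MeI and Ag2O in MeCN would give 14.

**Step 8.** The most likely failure is oxidation of the electron-rich para-methoxyphenol (quinone formation or oxidative coupling) competing with oxidation of the alcohol, or uncontrolled ring closure of 19 on the oxidant surface. The fallback masks the phenol during desilylation and oxidation; it sets out from 17 and returns at 19.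
- MOMCl and i-Pr2NEt (CH2Cl2) would give racemic tert-butyl{1-[4-isopropoxy-5-methoxy-2-(methoxymethoxy)phenyl]-3-(3,4,5-trimethoxyphenyl)prop-2-ynyloxy}dimethylsilane F7.
- TBAF (THF) would give racemic 1-[4-isopropoxy-5-methoxy-2-(methoxymethoxy)phenyl]-3-(3,4,5-trimethoxyphenyl)prop-2-yn-1-ol F8.
- MnO2 or Dess–Martin periodinane would give 1-[4-isopropoxy-5-methoxy-2-(methoxymethoxy)phenyl]-3-(3,4,5-trimethoxyphenyl)prop-2-yn-1-one F9.
- Brief treatment with HCl in MeOH would remove the acetal and give 19; any 21 formed under the acid is the product of step 9 in any case.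

**Step 3.** The most likely failure is incomplete or double tin–lithium exchange on 8, so that residual n-BuLi or a dilithio species attacks the aldehyde, together with base-induced decomposition of the electrophilic ynal 7. The fallback reverses the polarity of the C4–C3/C4–C4a assembly and avoids both 7 and the mono-lithiation; it sets out from acetylide 5 (made from 4 as in step 2) and returns at 10.
- Prop-2-yn-1-ol would be hydrostannylated (Bu3SnH, AIBN, 80 °C) and the (E) isomer separated, giving (E)-3-(tributylstannyl)prop-2-en-1-ol F10.
- MnO2 in CH2Cl2 would give (E)-3-(tributylstannyl)prop-2-enal F11.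
- Addition of 5 at −78 °C would give 10.

## Further compounds

F1 | step 6 | (E)-3,3-diethoxy-1-(tributylstannyl)prop-1-ene | CCCC[Sn](CCCC)(CCCC)/C=C/C(OCC)OCC
F2 | step 6 | racemic 4-[(E)-3,3-diethoxyprop-1-enyl]-3-isopropoxy-4-methoxycyclobut-2-en-1-one | O=C1C=C(OC(C)C)C1(OC)/C=C/C(OCC)OCC
F3 | step 6 | 2-(diethoxymethyl)-5-isopropoxy-4-methoxyphenol | CCOC(OCC)c1cc(OC)c(OC(C)C)cc1O
F4 | step 6 | 2-hydroxy-4-isopropoxy-5-methoxybenzaldehyde | O=Cc1cc(OC)c(OC(C)C)cc1O
F5 | step 5 | racemic tert-butyl{[(E)-1-iodo-5-(3,4,5-trimethoxyphenyl)pent-1-en-4-yn-3-yl]oxy}dimethylsilane | I/C=C/C(O[Si](C)(C)C(C)(C)C)C#Cc1cc(OC)c(OC)c(OC)c1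
F6 | step 5 | 4-hydroxy-3-isopropoxy-4-[(E)-3-(tert-butyldimethylsilyloxy)-5-(3,4,5-trimethoxyphenyl)pent-1-en-4-ynyl]cyclobut-2-en-1-one (diastereomer mixture) | O=C1C=C(OC(C)C)C1(O)/C=C/C(O[Si](C)(C)C(C)(C)C)C#Cc1cc(OC)c(OC)c(OC)c1
F7 | step 8 | racemic tert-butyl{1-[4-isopropoxy-5-methoxy-2-(methoxymethoxy)phenyl]-3-(3,4,5-trimethoxyphenyl)prop-2-ynyloxy}dimethylsilane | COCOc1cc(OC(C)C)c(OC)cc1C(O[Si](C)(C)C(C)(C)C)C#Cc1cc(OC)c(OC)c(OC)c1
F8 | step 8 | racemic 1-[4-isopropoxy-5-methoxy-2-(methoxymethoxy)phenyl]-3-(3,4,5-trimethoxyphenyl)prop-2-yn-1-ol | COCOc1cc(OC(C)C)c(OC)cc1C(O)C#Cc1cc(OC)c(OC)c(OC)c1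
F9 | step 8 | 1-[4-isopropoxy-5-methoxy-2-(methoxymethoxy)phenyl]-3-(3,4,5-trimethoxyphenyl)prop-2-yn-1-one | COCOc1cc(OC(C)C)c(OC)cc1C(=O)C#Cc1cc(OC)c(OC)c(OC)c1
F10 | step 3 | (E)-3-(tributylstannyl)prop-2-en-1-ol | CCCC[Sn](CCCC)(CCCC)/C=C/CO
F11 | step 3 | (E)-3-(tributylstannyl)prop-2-enal | CCCC[Sn](CCCC)(CCCC)/C=C/C=O
A1 | alternative 1 | 7-(benzyloxy)-6-methoxy-2-(3,4,5-trimethoxyphenyl)-4H-chromen-4-one | COc1cc2c(=O)cc(-c3cc(OC)c(OC)c(OC)c3)oc2cc1OCc1ccccc1
A2 | alternative 1 | 5-(benzyloxy)-2-iodo-4-methoxyphenol | COc1cc(I)c(O)cc1OCc1ccccc1
A3 | alternative 2 | 1-(2,4-dihydroxy-5-methoxyphenyl)-3-(3,4,5-trimethoxyphenyl)prop-2-yn-1-one | COc1cc(C(=O)C#Cc2cc(OC)c(OC)c(OC)c2)c(O)cc1O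
A4 | alternative 2 | 1,4-dimethoxy-1,3-bis(trimethylsilyloxy)buta-1,3-diene (mixture of double-bond isomers) | COC=C(O[Si](C)(C)C)C=C(OC)O[Si](C)(C)C
A5 | alternative 2 | 1-(3,4,5-trimethoxyphenyl)penta-1,4-diyn-3-one | C#CC(=O)C#Cc1cc(OC)c(OC)c(OC)c1
A6 | alternative 3 | racemic 5-tert-butoxy-4-methoxy-2-[1-(tert-butyldimethylsilyloxy)-3-(3,4,5-trimethoxyphenyl)prop-2-ynyl]phenol | COc1cc(C(O[Si](C)(C)C(C)(C)C)C#Cc2cc(OC)c(OC)c(OC)c2)c(O)cc1OC(C)(C)C
A7 | alternative 3 | pentacarbonyl[(1-tert-butoxyethenyl)(methoxy)carbene]chromium | COC(C(=C)OC(C)(C)C)=[Cr](=C=O)(=C=O)(=C=O)(=C=O)=C=O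
A8 | alternative 3 | racemic tert-butyl{[1-(3,4,5-trimethoxyphenyl)penta-1,4-diyn-3-yl]oxy}dimethylsilane | C#CC(O[Si](C)(C)C(C)(C)C)C#Cc1cc(OC)c(OC)c(OC)c1
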